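**Strategy**

Everything rests on disconnecting the aryl–oxygen bond between the benzylic oxygen O4 and the ring-fusion carbon C4a of the 1,4-benzodioxane. The other dioxane oxygen, O1, sits ortho to C4a and para to the flavonol, so an aryl bromide at C4a carrying the O1-linked side chain can be closed by a palladium-catalysed intramolecular etherification that forms the dioxane ring with both stereocentres retained. The precursor is a syn (1S,2S)-1-aryl-2-(2-bromo-4-cyanophenoxy)propane-1,3-diol 3-benzyl ether, made by an Evans glycolate aldol reaction. The nitrile then serves as the anchor for building the flavonol (rings A and C) by a one-pot Claisen–Schmidt/Algar–Flynn–Oyamada sequence, and global hydrogenolysis releases the target.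

Key step: step 5

Assumption: the oxazolidinone 2 and the acetophenone 14 are treated as purchasable; benzodioxane atoms are numbered O1, C2 (CH2O-bearing), C3 (aryl-bearing), O4, C4a–C8a.

**Route**

Step 1
Reactants: 1 3-bromo-4-hydroxybenzonitrile; 2 (4R)-4-benzyl-3-(chloroacetyl)-1,3-oxazolidin-2-one
Product: 3 3-bromo-4-{2-[(4R)-4-benzyl-2-oxo-1,3-oxazolidin-3-yl]-2-oxoethoxy}benzonitrile
Conditions: K2CO3, NaI (cat.), acetone, 50 °C
Reagents that add atoms: none
Why: Williamson etherification (SN2, iodide-assisted), in which the acidic 2-bromo-4-cyanophenol is fully ionised by K2CO3 and displaces the activated primary α-chloride, while the weakly nucleophilic phenoxide should spare the imide carbonyl and the auxiliary stereocentre.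

Step 2
Reactants: 3 the aryloxyacetyl imide; 4 4-(benzyloxy)-3-methoxybenzaldehyde
Product: 7 (4R)-4-benzyl-3-[(2R,3S)-3-(4-benzyloxy-3-methoxyphenyl)-2-(2-bromo-4-cyanophenoxy)-3-hydroxypropanoyl]-1,3-oxazolidin-2-one, via Z-boron enolate 5 (not isolated), via boron aldolate 6 (not isolated)
Conditions: Bu2BOTf, i-Pr2NEt, CH2Cl2, −78 to 0 °C; then 4, −78 to 0 °C; pH 7 buffer, MeOH, H2O2, 0 °C
Reagents that add atoms: none
Why: Evans syn glycolate aldol reaction, in which soft enolisation should give only the Z-boron enolate 5, which adds to the aldehyde through a closed chair (Zimmerman–Traxler) transition state on the enolate face opposite the benzyl group of the (R)-auxiliary and so sets C2 as R and C3 as S (syn) in one operation.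

Step 3
Reactants: 7 the syn aldol adduct
Product: 8 3-bromo-4-{[(1S,2S)-1-(4-benzyloxy-3-methoxyphenyl)-1,3-dihydroxypropan-2-yl]oxy}benzonitrile
Conditions: NaBH4, THF/H2O, 0 °C to rt
Reagents that add atoms: none
Why: Reductive removal of the oxazolidinone auxiliary, in which borohydride attacks the activated exocyclic imide carbonyl and takes it to the primary alcohol while nitrile, aryl bromide and both stereocentres stay untouched (C2 becomes S only through the change in substituent priorities).

Step 4
Reactants: 8 the syn 1,3-diol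
Product: 10 4-{[(1S,2S)-3-(benzyloxy)-1-(4-benzyloxy-3-methoxyphenyl)-1-hydroxypropan-2-yl]oxy}-3-bromobenzonitrile, via dibutylstannylene acetal 9 (not isolated)
Conditions: Bu2SnO, toluene, reflux (−H2O); then BnBr, Bu4NI, 90 °C
Reagents that add atoms: benzyl bromide, BrCc1ccccc1
Why: Stannylene-acetal-directed regioselective O-alkylation, in which the unhindered primary oxygen of the six-membered dibutylstannylene 9 is the more nucleophilic one, so benzylation should occur there and leave the secondary benzylic hydroxyl free for the ring closure.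

Step 5
Reactants: 10 the bromo alcohol
Product: 11 (2S,3S)-3-(4-benzyloxy-3-methoxyphenyl)-2-[(benzyloxy)methyl]-2,3-dihydro-1,4-benzodioxine-6-carbonitrile
Conditions: Pd(OAc)2 (5 mol %), 2-(di-tert-butylphosphino)-1,1'-binaphthyl (6 mol %), Cs2CO3, toluene, 80 °C
Reagents that add atoms: none
Why: Buchwald–Hartwig-type intramolecular aryl etherification: zerovalent palladium, formed in situ from Pd(OAc)2 and the bulky electron-rich monophosphine, inserts into the C–Br bond ortho to the aryl ether oxygen, Cs2CO3 exchanges bromide for the tethered benzylic alkoxide, and C(sp2)–O reductive elimination from the resulting seven-membered aryl(alkoxo) chelate of divalent palladium forms the O4–C4a bond. The closest known reaction type is the palladium-catalysed cyclisation of 2-(2-bromophenoxy)ethanols to 1,4-benzodioxanes, which is known for secondary alcohols. The 1,4-dioxane ring is closed in a six-membered mode, formally a 6-exo displacement of bromide at the aryl carbon by the alkoxide oxygen, realised as ring contraction of the palladacycle. No stereocentre is created: C2 and C3 come from the aldol step, the carbinol C–O bond is never broken and neither centre is acidic, so the syn (1S,2S) pattern should be carried with retention into the trans-(2S,3S) ring. The step needs C–O reductive elimination to outrun β-hydride elimination of the secondary benzylic alkoxide, which the bulky di-tert-butylphosphine ligand and the favourable six-membered closure should secure; site selectivity between the two hydroxyls is secured because the primary one is already a benzyl ether.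

Step 6
Reactants: 11 the benzodioxane nitrile
Product: 13 (2S,3S)-3-(4-benzyloxy-3-methoxyphenyl)-2-[(benzyloxy)methyl]-2,3-dihydro-1,4-benzodioxine-6-carbaldehyde, via N-aluminio imine 12 (not isolated)
Conditions: i-Bu2AlH, CH2Cl2, −78 °C; then 1 M HCl, 0 °C
Reagents that add atoms: water, O
Why: Partial hydride reduction of the aryl nitrile should stop at the N-aluminio imine 12, which is hydrolysed to the aldehyde on acidic work-up, the ethers and both stereocentres being inert to the hydride.

Step 7
Reactants: 13 the benzodioxane aldehyde; 14 1-[2,4-bis(benzyloxy)-6-hydroxyphenyl]ethan-1-one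
Product: 17 5,7-bis(benzyloxy)-2-{(2S,3S)-3-(4-benzyloxy-3-methoxyphenyl)-2-[(benzyloxy)methyl]-2,3-dihydro-1,4-benzodioxin-6-yl}-3-hydroxy-4H-chromen-4-one, via chalcone 15 (not isolated), via dihydroflavonol 16 (not isolated)
Conditions: KOH (aq.), EtOH/THF, rt; then H2O2 (30% aq.), NaOH (aq.), MeOH, 0 °C to rt
Reagents that add atoms: hydrogen peroxide, OO
Why: One-pot Claisen–Schmidt condensation to the E-chalcone 15 followed by Algar–Flynn–Oyamada oxidative cyclisation (phenoxide conjugate addition with trapping by H2O2, then oxidation of dihydroflavonol 16) should build the pyranone ring C of the 3-hydroxyflavone, the non-enolisable benzodioxane stereocentres and the benzyl-masked guaiacyl phenol being unaffected by the base.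

Step 8
Reactants: 17 the tetra-O-benzyl flavonol
Product: 18 2,3-dehydrosilybin B, 3,5,7-trihydroxy-2-[(2S,3S)-3-(4-hydroxy-3-methoxyphenyl)-2-(hydroxymethyl)-2,3-dihydro-1,4-benzodioxin-6-yl]-4H-chromen-4-one
Conditions: H2 (1 atm), Pd/C (10%), EtOAc/MeOH, rt
Reagents that add atoms: none
Why: Catalytic hydrogenolysis should remove the three aryl benzyl ethers and the primary alkyl benzyl ether in one operation, while the flavonol C2=C3 bond and the cyclic benzylic aryl ether of the dioxane, which cleaves far more slowly than O-benzyl groups, are expected to survive if the reaction is stopped at the calculated hydrogen uptake.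

**Compound list**

1 | 3-bromo-4-hydroxybenzonitrile | N#Cc1ccc(O)c(Br)c1 | starting material
2 | (4R)-4-benzyl-3-(chloroacetyl)-1,3-oxazolidin-2-one | O=C(CCl)N1[C@H](Cc2ccccc2)COC1=O | starting material
3 | 3-bromo-4-{2-[(4R)-4-benzyl-2-oxo-1,3-oxazolidin-3-yl]-2-oxoethoxy}benzonitrile | N#Cc1ccc(OCC(=O)N2[C@H](Cc3ccccc3)COC2=O)c(Br)c1 | intermediate
4 | 4-(benzyloxy)-3-methoxybenzaldehyde (O-benzylvanillin) | COc1cc(C=O)ccc1OCc1ccccc1 | starting material
5 | Z-dibutylboron enolate of imide 3 (aryloxy group cis to the boryloxy group) | CCCCB(CCCC)O/C(=C\Oc1ccc(C#N)cc1Br)N1[C@H](Cc2ccccc2)COC1=O | intermediate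
6 | O-dibutylboryl aldolate of 7 | COc1cc([C@H](OB(CCCC)CCCC)[C@@H](Oc2ccc(C#N)cc2Br)C(=O)N2[C@H](Cc3ccccc3)COC2=O)ccc1OCc1ccccc1 | intermediate
7 | (4R)-4-benzyl-3-[(2R,3S)-3-(4-benzyloxy-3-methoxyphenyl)-2-(2-bromo-4-cyanophenoxy)-3-hydroxypropanoyl]-1,3-oxazolidin-2-one | COc1cc([C@H](O)[C@@H](Oc2ccc(C#N)cc2Br)C(=O)N2[C@H](Cc3ccccc3)COC2=O)ccc1OCc1ccccc1 | intermediate
8 | 3-bromo-4-{[(1S,2S)-1-(4-benzyloxy-3-methoxyphenyl)-1,3-dihydroxypropan-2-yl]oxy}benzonitrile | COc1cc([C@H](O)[C@@H](Oc2ccc(C#N)cc2Br)CO)ccc1OCc1ccccc1 | intermediate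
9 | 3-bromo-4-{[(4S,5S)-4-(4-benzyloxy-3-methoxyphenyl)-2,2-dibutyl-1,3,2-dioxastanninan-5-yl]oxy}benzonitrile (stannylene acetal of 8) | COc1cc([C@@H]2O[Sn](CCCC)(CCCC)OC[C@@H]2Oc2ccc(C#N)cc2Br)ccc1OCc1ccccc1 | intermediate
10 | 4-{[(1S,2S)-3-(benzyloxy)-1-(4-benzyloxy-3-methoxyphenyl)-1-hydroxypropan-2-yl]oxy}-3-bromobenzonitrile | COc1cc([C@H](O)[C@@H](Oc2ccc(C#N)cc2Br)COCc2ccccc2)ccc1OCc1ccccc1 | intermediate
11 | (2S,3S)-3-(4-benzyloxy-3-methoxyphenyl)-2-[(benzyloxy)methyl]-2,3-dihydro-1,4-benzodioxine-6-carbonitrile | COc1cc([C@@H]2Oc3cc(C#N)ccc3O[C@H]2COCc2ccccc2)ccc1OCc1ccccc1 | intermediate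
12 | N-(diisobutylaluminio) imine of aldehyde 13 | COc1cc([C@@H]2Oc3cc(C=N[Al](CC(C)C)CC(C)C)ccc3O[C@H]2COCc2ccccc2)ccc1OCc1ccccc1 | intermediate
13 | (2S,3S)-3-(4-benzyloxy-3-methoxyphenyl)-2-[(benzyloxy)methyl]-2,3-dihydro-1,4-benzodioxine-6-carbaldehyde | COc1cc([C@@H]2Oc3cc(C=O)ccc3O[C@H]2COCc2ccccc2)ccc1OCc1ccccc1 | intermediate
14 | 1-[2,4-bis(benzyloxy)-6-hydroxyphenyl]ethan-1-one | CC(=O)c1c(O)cc(OCc2ccccc2)cc1OCc1ccccc1 | starting material
15 | (E)-1-[2,4-bis(benzyloxy)-6-hydroxyphenyl]-3-{(2S,3S)-3-(4-benzyloxy-3-methoxyphenyl)-2-[(benzyloxy)methyl]-2,3-dihydro-1,4-benzodioxin-6-yl}prop-2-en-1-one | COc1cc([C@@H]2Oc3cc(/C=C/C(=O)c4c(O)cc(OCc5ccccc5)cc4OCc4ccccc4)ccc3O[C@H]2COCc2ccccc2)ccc1OCc1ccccc1 | intermediate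
16 | 5,7-bis(benzyloxy)-2-{(2S,3S)-3-(4-benzyloxy-3-methoxyphenyl)-2-[(benzyloxy)methyl]-2,3-dihydro-1,4-benzodioxin-6-yl}-3-hydroxychroman-4-one (2,3-trans, both trans diastereomers at the chromanone) | COc1cc([C@@H]2Oc3cc(C4Oc5cc(OCc6ccccc6)cc(OCc6ccccc6)c5C(=O)C4O)ccc3O[C@H]2COCc2ccccc2)ccc1OCc1ccccc1 | intermediate
17 | 5,7-bis(benzyloxy)-2-{(2S,3S)-3-(4-benzyloxy-3-methoxyphenyl)-2-[(benzyloxy)methyl]-2,3-dihydro-1,4-benzodioxin-6-yl}-3-hydroxy-4H-chromen-4-one | COc1cc([C@@H]2Oc3cc(-c4oc5cc(OCc6ccccc6)cc(OCc6ccccc6)c5c(=O)c4O)ccc3O[C@H]2COCc2ccccc2)ccc1OCc1ccccc1 | intermediate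
18 | 2,3-dehydrosilybin B | COc1cc([C@@H]2Oc3cc(-c4oc5cc(O)cc(O)c5c(=O)c4O)ccc3O[C@H]2CO)ccc1O | target

**Step count and risks**

Total step count: 8. Longest linear sequence: 8 (steps 1 to 8; compounds 2, 4 and 14 are bought).

Steps most likely to fail:

Step 5. β-Hydride elimination from the secondary benzylic alkoxide on divalent palladium may outrun C–O reductive elimination, which oxidises the carbinol and reduces the C–Br bond instead of closing the ring. The fallback sets out from 10 and comes back at 11. It swaps the mechanism for a copper-catalysed Ullmann-type ring closure (CuI, 8-hydroxyquinoline, Cs2CO3, toluene, 110 °C), where the same O4–C4a bond forms from a univalent-copper alkoxide that has no comparable β-hydride channel. No new compound is made on the way.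

Step 7. Ring closure in the Algar–Flynn–Oyamada stage may go through the α-carbon (five-membered aurone-type closure), a course that a 6'-alkoxy group on the chalcone is known to favour, and the condensation may be incomplete in the one-pot regime. The fallback sets out from 13 and 14 and comes back at 17. The sequence is stopped after the KOH stage and chalcone 15 is isolated. Oxidative cyclisation with catalytic I2 in DMSO at 120 °C should give 5,7-bis(benzyloxy)-2-{(2S,3S)-3-(4-benzyloxy-3-methoxyphenyl)-2-[(benzyloxy)methyl]-2,3-dihydro-1,4-benzodioxin-6-yl}-4H-chromen-4-one F1. Epoxidation of its C2=C3 bond with dimethyldioxirane (acetone/CH2Cl2, 0 °C) should give the flavone 2,3-epoxide F2. Catalytic TsOH then opens the epoxide, which tautomerises to the 3-hydroxyflavone 17.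

Step 4. Site selectivity in the alkylation of the stannylene may be poor, with benzylation of the secondary benzylic oxygen or double benzylation. The fallback sets out from 8 and comes back at 11. Kinetic silylation (TBSCl, imidazole, DMF, 0 °C) should give the primary silyl ether 3-bromo-4-{[(1S,2S)-1-(4-benzyloxy-3-methoxyphenyl)-3-(tert-butyldimethylsilyloxy)-1-hydroxypropan-2-yl]oxy}benzonitrile F3. The palladium-catalysed ring closure of step 5 then gives (2S,3S)-3-(4-benzyloxy-3-methoxyphenyl)-2-[(tert-butyldimethylsilyloxy)methyl]-2,3-dihydro-1,4-benzodioxine-6-carbonitrile F4. Bu4NF in THF releases (2S,3S)-3-(4-benzyloxy-3-methoxyphenyl)-2-(hydroxymethyl)-2,3-dihydro-1,4-benzodioxine-6-carbonitrile F5. With only one hydroxyl left, NaH and BnBr in DMF then give 11 without any selectivity question.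

**Further compounds**

F0 | step 5 | none | none
F1 | step 7 | 5,7-bis(benzyloxy)-2-{(2S,3S)-3-(4-benzyloxy-3-methoxyphenyl)-2-[(benzyloxy)methyl]-2,3-dihydro-1,4-benzodioxin-6-yl}-4H-chromen-4-one | COc1cc([C@@H]2Oc3cc(-c4cc(=O)c5c(OCc6ccccc6)cc(OCc6ccccc6)cc5o4)ccc3O[C@H]2COCc2ccccc2)ccc1OCc1ccccc1
F2 | step 7 | 2,3-epoxide of flavone F1 (4,6-bis(benzyloxy)-1a-aryl-1a,7a-dihydro-7H-oxireno[2,3-b]chromen-7-one, epoxide configuration undefined) | COc1cc([C@@H]2Oc3cc(C45OC4C(=O)c4c(OCc6ccccc6)cc(OCc6ccccc6)cc4O5)ccc3O[C@H]2COCc2ccccc2)ccc1OCc1ccccc1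
F3 | step 4 | 3-bromo-4-{[(1S,2S)-1-(4-benzyloxy-3-methoxyphenyl)-3-(tert-butyldimethylsilyloxy)-1-hydroxypropan-2-yl]oxy}benzonitrile | COc1cc([C@H](O)[C@@H](Oc2ccc(C#N)cc2Br)CO[Si](C)(C)C(C)(C)C)ccc1OCc1ccccc1
F4 | step 4 | (2S,3S)-3-(4-benzyloxy-3-methoxyphenyl)-2-[(tert-butyldimethylsilyloxy)methyl]-2,3-dihydro-1,4-benzodioxine-6-carbonitrile | COc1cc([C@@H]2Oc3cc(C#N)ccc3O[C@H]2CO[Si](C)(C)C(C)(C)C)ccc1OCc1ccccc1
F5 | step 4 | (2S,3S)-3-(4-benzyloxy-3-methoxyphenyl)-2-(hydroxymethyl)-2,3-dihydro-1,4-benzodioxine-6-carbonitrile | COc1cc([C@@H]2Oc3cc(C#N)ccc3O[C@H]2CO)ccc1OCc1ccccc1
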